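Every flask starts from 0.10 M of starting material, and the runs so far differ in enzyme, from 0.0049 mol% to 0.026 mol%.

the same everywhere: starting material 0.10 M

| run | enzyme | remark | time |
|---|---|---|---|
| Saturday's | 0.0049 mol% | run made earlier |  |
| Friday's | 0.012 mol% | run made earlier |  |
| Thursday's | 0.026 mol% | run made earlier |  |
| birch | 0.006 mol% |  | 20 d |
| elm | 0.01 mol% |  | 20 d |
| alder | 0.015 mol% |  | 20 d |
| ash | 0.025 mol% |  | 20 d |

| Saturday's: time / d | Saturday's: product / % | Friday's: time / d | Friday's: product / % | Thursday's: time / d | Thursday's: product / % |
|---|---|---|---|---|---|
| 3.00 | 62.0 | 1.04 | 57.6 | 1.25 | 76.4 |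
| 6.00 | 77.5 | 2.00 | 71.5 | 4.00 | 89.1 |
| 8.00 | 80.3 | 4.00 | 82.8 | 6.00 | 91.6 |
| 12.0 | 84.6 | 8.00 | 90.0 | 10.0 | 93.1 |
| 15.0 | 86.2 | 15.0 | 93.0 | 15.0 | 96.4 |

(readings scatter by 1 percentage point)

- the analysis behind the earlier runs scatters by 1 percentage point, standard deviation
- "hardly changes" means that all values lie within two and a half points (for a concentration: within two and a half percent of the largest)

- amount of product at the end, in percent of the starting material charged for birch, elm, alder, ash, in this order
- the course of these numbers from the first flask to the last (rises all the way / hardly changes / rises, then falls / falls, then rises / falls all the way)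

My first estimate is a rule of three, with no rate law. If the enzyme comes through unchanged, a flask with less of it is Thursday's flask on a slower clock. Birch's 20 d then counts as 4.62 d. I call this the Thursday-equivalent time: the time multiplied by the flask's loading and divided by Thursday's. Elm gets 7.69 d, alder 11.5 d and ash 19.2 d.

But this needs the enzyme to survive, which is Selwyn's test. Saturday's flask is the hard case, with the least enzyme. Its reading of 86.2% at 15.0 d counts as 6.12 d on Friday's clock, which falls between Friday's readings at 4.00 d and 8.00 d. The mean of those readings is 86.4%, so the objection fails within the scatter of 1 percentage point.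

So I read brackets off Thursday's run: birch between 89.1% and 91.6%, elm between 91.6% and 93.1%, alder between 93.1% and 96.4%. A second objection is that ash lies later than Thursday's last reading, so for ash I have a floor near 96.4% and no bracket. That is enough for the shape, because from the top of birch's bracket to ash's floor the readings climb 4.8 points, which clears the margin for a flat row, and no run ever falls. I expect a steady rise.

The forecast gives 90.7%, 93.5%, 95.2% and 96.8%, and says rises all the way, holding that “Selwyn's test therefore passes, so the enzyme survives and only enzyme × time matters”. Its elm stands above my bracket, by less than the scatter of one reading.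

The flasks give 90.5%, 93.3%, 94.9% and 96.4%, and the course rises all the way.

    starting material + enzyme → product + enzyme, rate k1*[starting material]^2.5*[enzyme]/(1 + ([starting material]/Kh1)^2.5) (0.0910 M, k = 71.0 L²·⁵ mol⁻²·⁵ s⁻¹)

Birch's 90.5% lies inside the bracket set by its 4.62 d. Alder at 10.0 d counts as 5.77 d and holds 91.8%, beside Thursday's 91.6% at 6.00 d. Birch's shortfall is mainly one of time: with its enzyme still at 100%, a reading at 200 d, or 46.2 d on the same clock, gives 98.0%, a gain of 7.5 points and 79% of what is missing.

The data are calculated on assumed constants; the scatter is artificial.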